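All runs were computed with constants of no real substance; the scatter is artificial.

The constants of this chemistry are hidden, so the one you can read is a rise constant k, the rate at which the target closes on its plateau if its climb is taken as simple first-order.

| flask | substrate | first nucleophile | second nucleophile | capture agent | temperature | remark | time |
|---|---|---|---|---|---|---|---|
| winter | 10 mM | 50 mM | 50 mM | 6 mM | 55 °C | run made earlier |  |
| dawn | 40 mM | 50 mM | 50 mM | 6 mM | 88 °C | run made earlier |  |
| south | 20 mM | 50.0 mM | 50.0 mM | 6.00 mM | 40 °C |  | 8.0 min |
| east | 20 mM | 50.0 mM | 50.0 mM | 6.00 mM | 100 °C |  | 8.0 min |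
| west | 20 mM | 50.0 mM | 50.0 mM | 6.00 mM | 70 °C |  | 8.0 min |

winter run (percent of the substrate charged): time / min: target / % = 1.00: 2.8; 2.00: 6.1; 3.00: 7.9; 4.00: 9.5

dawn run (percent of the substrate charged): time / s: target / % = 10.0: 4.6; 15.0: 7.9; 40.0: 11.7

(readings scatter by 0.3 percentage points)

- the earlier runs were read with a standard deviation of 0.3 percentage points

- the best flask by amount of target, in percent of the substrate charged; "all alike" if 1.5 percentage points covers them all (south / east / west / all alike)
- amount of target at the end, in percent of the substrate charged, south
- amount of target at the end, in percent of the substrate charged, east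
- amount of target at the end, in percent of the substrate charged, west

Winter's readings at 2.00 min and 4.00 min give k = 0.292 min⁻¹ and a plateau of 13.8%, both carrying the scatter of the readings. Dawn takes two rounds. With its last reading as the plateau, k = 4.50 min⁻¹. Put that back in and 40.0 s falls short of the full rise, so the plateau becomes 12.3% and k becomes 4.10 min⁻¹.

West's 70 °C lies near the middle of 55 °C and 88 °C, so I take the geometric mean, k = 1.10 min⁻¹, and west gets 8.76 rise times. This N, the rise constant times the time the flask runs, is the quantity to carry. South's 40 °C sits as far below winter as west sits above it, so k = 0.0780 min⁻¹ and N = 0.624, which puts south's target at 6.40%. West, with its rise over on this count, takes the mean of the plateaus, 13.0%. East is hotter than dawn, so I reckon its N above 32.8.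

The weak link is the plateau itself. Dawn's last reading stands at N = 2.74, while east runs much further and west further too. No reading shows that the target stays on its plateau that far out. Winter and dawn also differ in substrate as well as in temperature, so the step from 13.8% to 12.3% can't be put on either setting. For east I therefore commit to 12.3%, the plateau read from the nearest run, as an uncertain estimate, and I commit to west as best, a thin choice at 13.0% against 12.3%.

The forecast named west, with 5% for south, below mine, 14% for west, above mine, and 11.5% for east, which is dawn's last reading taken over, and it said “At 100 °C it finishes within seconds, at about 12%, with some risk of loss.”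

The flasks give west as best: south 4.85%, east 4.19%, west 13.3%.

    substrate → open intermediate (k = 0.00930 s⁻¹, Ea = 92.0 kJ mol⁻¹)
    first nucleophile + open intermediate → target (k = 1.50 M⁻¹ s⁻¹, Ea = 41.0 kJ mol⁻¹)
    second nucleophile + open intermediate → other capture product (k = 3.90 M⁻¹ s⁻¹, Ea = 42.0 kJ mol⁻¹)
    open intermediate → solvolysis product (k = 0.0660 s⁻¹, Ea = 93.0 kJ mol⁻¹)
    target ⇌ isomer of the product (K = 4.30, k = 0.00160 s⁻¹, Ea = 100 kJ mol⁻¹, ΔH = −24.0 kJ mol⁻¹)
    open intermediate + capture agent → trapped intermediate (k = 0.120 M⁻¹ s⁻¹, Ea = 56.0 kJ mol⁻¹)
    (constants at 70 °C)

South has not come to rest: at N = 0.624 it holds 81.6% of its substrate, and by 80.0 min its target stands at 21.0%. East has: its target is 4.19% at 80.0 min, as at 8.0 min. West, with N = 8.76 and 1.15% substrate left, looks finished but is not at rest. At 8.00 min west's target is made at 0.149 of the rate at which it is used up, each step taken net. West's isomer of the product grows from 9.44% at that time to 18.7% at 80.0 min, and by 80.0 min west's target has fallen to 4.34%.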